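The seven-membered ring is opened at C6–C7. The sequence C6(O)–C7H2–C8(CH3)=C9H–C10(=O) in that ring is the trace of a C6 aldehyde that has undergone a carbonyl-ene reaction with a methallyl ketone (C7–C10) attached to C1. In one operation the key step makes C6–C7, closes the cycloheptenone onto the cyclopentane, sets C6 and, after alkene migration, gives the C8=C9–C10 enone. Precursor 20 is a cyclopentane with the C5 formyl group and the C1 3-methylbut-3-enoyl group trans to each other, next to the silyl-protected isopropyl carbinol C4. C1 comes from an enantioselective conjugate addition. C5 and C4 are relayed from it.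

Key step: step 10

Numbering: C1 quaternary methyl-bearing fusion carbon, C2/C3 ring CH2, C4 isopropyl carbinol, C5 fusion CH, C6 ester CH, C7 CH2, C8 methyl-bearing alkene carbon, C9 alkene CH, C10 ketone. The target is (1S,4R,5S,6S).
Assumption: the C10 carbinol centre of 12–19 is carried as an epimer mixture because step 9 erases it. The CIP label of C5 changes between compounds only because substituent priorities change.

Step 1
Reactants: 1 3-methylcyclopent-2-en-1-one; 2 hex-1-yne
Product: 5 triethyl({(3R)-3-[(E)-hex-1-en-1-yl]-3-methylcyclopent-1-en-1-yl}oxy)silane, via alkenylalane 3 (not isolated), via aluminium enolate 4 (not isolated)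
Conditions: 2, iBu2AlH, hexane, 50 °C; then 1, Cu(OTf)2 (5 mol %), N,N-bis[1-(naphthalen-2-yl)ethyl]-P,P-diphenylphosphinous amide (10 mol %, the antipode that gives (R)-5), Et2O, −30 °C; then Et3SiOTf, −78 → 0 °C
Reagents that add atoms: hex-1-yne, CCCCC#C; triethylsilyl trifluoromethanesulfonate, CC[Si](CC)(CC)OS(=O)(=O)C(F)(F)F
Why: Copper-catalysed enantioselective conjugate addition of an alkenylalane (made by syn-hydroalumination) to a β-methyl cyclic enone sets quaternary C1 under ligand control, and O-silylation of the aluminium enolate keeps the enolate at C5, a position that deprotonation of the free ketone cannot reach.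

Step 2
Reactants: 5 enol silane; 6 trimethyl orthoformate
Product: 7 (3R)-2-(dimethoxymethyl)-3-[(E)-hex-1-en-1-yl]-3-methylcyclopentan-1-one (both C2 epimers)
Conditions: 6 (3 equiv), Me3SiOTf (10 mol %), CH2Cl2, −78 °C; pyridine quench
Reagents that add atoms: trimethyl orthoformate 6, COC(OC)OC
Why: Mukaiyama-type alkylation of the enol silane by the dimethoxycarbenium ion puts C6 on C5 at the aldehyde oxidation level, and because methyl and alkenyl on C1 are too similar in size to steer the attack, C5 is left unset here and fixed in step 5.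

Step 3
Reactants: 7 keto acetal
Product: 9 (1S)-2-(dimethoxymethyl)-1-methyl-3-oxocyclopentane-1-carbaldehyde (both C2 epimers), via ozonide 8 (not isolated)
Conditions: O3, CH2Cl2, −78 °C (Sudan red 7B end-point); then PPh3, −78 → 23 °C
Reagents that add atoms: ozone, [O-][O+]=O
Why: Ozonolysis with reductive work-up cleaves the only C=C bond to the non-enolisable C10 aldehyde, and the dye end-point prevents excess ozone from oxidising the acetal C–H.

Step 4
Reactants: 9 keto aldehyde; 10 4,4,5,5-tetramethyl-2-(2-methylprop-2-en-1-yl)-1,3,2-dioxaborolane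
Product: 12 (3S)-2-(dimethoxymethyl)-3-(1-hydroxy-3-methylbut-3-en-1-yl)-3-methylcyclopentan-1-one (epimers at C2 and at the carbinol), via borate ester 11 (not isolated)
Conditions: 10 (1.5 equiv), toluene, 23 → 40 °C; then H2O (pH 7); crude product carried on
Reagents that add atoms: methallylboronic acid pinacol ester 10, C=C(C)CB1OC(C)(C)C(C)(C)O1
Why: Allylboration through a closed six-membered transition state adds to aldehydes but not to ketones, so C10 is methallylated in the presence of the free C4 ketone.

Step 5
Reactants: 12 hydroxy ketone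
Product: 14 (2S,3S)-2-(dimethoxymethyl)-3-methyl-3-{3-methyl-1-[(trimethylsilyl)oxy]but-3-en-1-yl}cyclopentan-1-one (acetal cis to methyl and trans to the side chain; carbinol epimers), via silyl ether 13 (not isolated)
Conditions: 1-(trimethylsilyl)imidazole, CH2Cl2, 23 °C; then DBU (1 equiv), 40 °C
Reagents that add atoms: 1-(trimethylsilyl)imidazole, C[Si](C)(C)n1ccnc1
Why: Silylation makes the C1 side chain a branched group much larger than methyl and stops the hydroxyl from adding to C6, so base epimerisation of C5 (α to the C4 ketone) should converge under thermodynamic control on the isomer with the acetal trans to that chain, which is the C1/C5 relationship of the target.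

Step 6
Reactants: 14 ketone; 15 isopropylmagnesium chloride
Product: 16 (1R,2R,3S)-2-(dimethoxymethyl)-3-methyl-3-{3-methyl-1-[(trimethylsilyl)oxy]but-3-en-1-yl}-1-(propan-2-yl)cyclopentan-1-ol
Conditions: 15 (3 equiv), anhydrous CeCl3 (3 equiv), THF, −78 °C, 1.5 h; then 14, −78 → −40 °C; aq. NH4Cl
Reagents that add atoms: isopropylmagnesium chloride 15, CC(C)[Mg]Cl
Why: Organocerium 1,2-addition suppresses enolisation and β-hydride reduction of the hindered ketone, and attack on the face of H5, opposite the adjacent acetal and the pseudoaxial C1 methyl, places the hydroxyl cis to C6 as required for (4R).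

Step 7
Reactants: 16 tertiary alcohol
Product: 17 C4 triethylsilyl ether of 16
Conditions: KN(SiMe3)2 (1.3 equiv), Et3SiCl (1.5 equiv), THF, −78 → 0 °C
Reagents that add atoms: chlorotriethylsilane, CC[Si](Cl)(CC)CC
Why: O-silylation of the potassium alkoxide works on hindered tertiary alcohols and avoids silyl triflate, which would also attack the dimethyl acetal.

Step 8
Reactants: 17 bis-silyl ether
Product: 19 (1R,2S,5R)-2-(1-hydroxy-3-methylbut-3-en-1-yl)-2-methyl-5-(propan-2-yl)-5-[(triethylsilyl)oxy]cyclopentane-1-carbaldehyde (carbinol epimers), via hydroxy acetal 18 (not isolated)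
Conditions: PPTS (0.3 equiv), acetone/H2O 9:1, 35 °C
Reagents that add atoms: water, O
Why: Mild acid hydrolysis removes the labile secondary trimethylsilyl ether and the acetal while the shielded tertiary triethylsilyl ether should survive, it is done before the acid-sensitive β,γ-unsaturated ketone exists, and the trans arrangement keeps the C10 hydroxyl from forming a lactol with C6.

Step 9
Reactants: 19 hydroxy aldehyde
Product: 20 (1R,2S,5R)-2-methyl-2-(3-methylbut-3-enoyl)-5-(propan-2-yl)-5-[(triethylsilyl)oxy]cyclopentane-1-carbaldehyde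
Conditions: Dess–Martin periodinane (1.3 equiv), NaHCO3, CH2Cl2, 0 → 23 °C; short pad of deactivated silica; used the same day
Reagents that add atoms: none
Why: Buffered Dess–Martin oxidation turns a homoallylic alcohol into the β,γ-unsaturated ketone without moving the alkene, leaves the aldehyde and C5 untouched, and merges both C10 epimers into one compound.

Step 10
Reactants: 20 keto aldehyde
Product: 22 (1R,3aS,8S,8aS)-8-hydroxy-3a,6-dimethyl-1-(propan-2-yl)-1-[(triethylsilyl)oxy]-2,3,3a,7,8,8a-hexahydroazulen-4(1H)-one, via exo-methylene isomer 21 (not isolated)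
Conditions: Me2AlCl (2.2 equiv), CH2Cl2 (0.005 M), −78 → −20 °C; aq. potassium sodium tartrate; then DBU (0.2 equiv), CH2Cl2, 0 °C
Reagents that add atoms: none
Why: Me2AlCl binds the formyl oxygen, the unsubstituted alkene terminus C7 bonds to C6 and an allylic hydrogen is transferred to oxygen, either in one six-centre event or via a short-lived tertiary C8 cation, after which methane loss gives the aluminium alkoxide and removes free acid. The closest known reaction is the Me2AlCl-promoted intramolecular carbonyl-ene cyclisation of formyl-substituted 1,1-disubstituted alkenes linked through the central ene carbon, which is established for six- and seven-membered carbocycles. The ring C1–C5–C6–C7–C8–C9–C10 closes with the carbonyl oxygen outside it and both alkene carbons as ring members (exo with respect to C=O, endo with respect to C=C). C6 is controlled by the aldehyde rotamer: the aluminium-bound oxygen sits over H5, away from the fully substituted C1 and C4, and the tether can reach only from the C1 side, so the attacked face gives H5 and H6 anti, which is (6S). The step needs bonding through C7 before the alkene drifts into conjugation: a neutral alkene can bond only through C7, bonding through C9 would need an enolate and give a strained trans-fused bicyclo[3.3.0]octane, and the proton-scavenging Al–CH3 groups hold back isomerisation, silyloxy elimination and C5 epimerisation. Hydrogen transfer from the methyl group gives 21, which catalytic DBU isomerises to the single conjugated enone 22.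

Step 11
Reactants: 22 silyl ether
Product: 23 (1R,3aS,8S,8aS)-1,8-dihydroxy-3a,6-dimethyl-1-(propan-2-yl)-2,3,3a,7,8,8a-hexahydroazulen-4(1H)-one
Conditions: HF·pyridine, pyridine, THF, 0 → 23 °C
Reagents that add atoms: none
Why: Fluoride-driven Si–O cleavage in a weakly acidic buffer frees the tertiary alcohol without the vinylogous retro-aldol or dehydration that a basic fluoride source could trigger.

Step 12
Reactants: 23 diol; 24 3,4-dimethoxybenzoyl chloride
Product: 25 (3R,3aS,4S,8aS)-3-hydroxy-6,8a-dimethyl-8-oxo-3-(propan-2-yl)-1,2,3,3a,4,5,8,8a-octahydroazulen-4-yl 3,4-dimethoxybenzoate (target)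
Conditions: 24 (1.5 equiv), pyridine, DMAP (0.2 equiv), CH2Cl2, 0 → 23 °C
Reagents that add atoms: 3,4-dimethoxybenzoyl chloride 24, COc1ccc(C(=O)Cl)cc1OC
Why: DMAP-catalysed acylation esterifies only the secondary C6 hydroxyl, with retention, because the tertiary C4 hydroxyl is too hindered, and the weak base avoids vinylogous elimination of the new ester.

Compound list
1 | 3-methylcyclopent-2-en-1-one | CC1=CC(=O)CC1 | starting material
2 | hex-1-yne | CCCCC#C | starting material
3 | (E)-hex-1-en-1-ylbis(2-methylpropyl)alane | CCCC/C=C/[Al](CC(C)C)CC(C)C | intermediate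
4 | bis(2-methylpropyl)aluminium enolate (O on C4, C4=C5) of (S)-3-[(E)-hex-1-enyl]-3-methylcyclopentanone | CCCC/C=C/[C@@]1(C)CCC(O[Al](CC(C)C)CC(C)C)=C1 | intermediate
5 | triethyl({(3R)-3-[(E)-hex-1-en-1-yl]-3-methylcyclopent-1-en-1-yl}oxy)silane | CCCC/C=C/[C@@]1(C)CCC(O[Si](CC)(CC)CC)=C1 | intermediate
6 | trimethyl orthoformate | COC(OC)OC | starting material
7 | (3R)-2-(dimethoxymethyl)-3-[(E)-hex-1-en-1-yl]-3-methylcyclopentan-1-one, C2 epimers | CCCC/C=C/[C@@]1(C)CCC(=O)C1C(OC)OC | intermediate
8 | secondary ozonide of 7 (3-butyl-1,2,4-trioxolan-5-yl on C1) | CCCCC1OOC(O1)[C@@]2(C)CCC(=O)C2C(OC)OC | intermediate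
9 | (1S)-2-(dimethoxymethyl)-1-methyl-3-oxocyclopentane-1-carbaldehyde, C2 epimers | O=C[C@@]1(C)CCC(=O)C1C(OC)OC | intermediate
10 | 4,4,5,5-tetramethyl-2-(2-methylprop-2-en-1-yl)-1,3,2-dioxaborolane | C=C(C)CB1OC(C)(C)C(C)(C)O1 | starting material
11 | pinacol borate ester of 12 | C=C(C)CC(OB1OC(C)(C)C(C)(C)O1)[C@@]2(C)CCC(=O)C2C(OC)OC | intermediate
12 | (3S)-2-(dimethoxymethyl)-3-(1-hydroxy-3-methylbut-3-en-1-yl)-3-methylcyclopentan-1-one, epimers at C2 and carbinol | C=C(C)CC(O)[C@@]1(C)CCC(=O)C1C(OC)OC | intermediate
13 | trimethylsilyl ether of 12, C2 epimers | C=C(C)CC(O[Si](C)(C)C)[C@@]1(C)CCC(=O)C1C(OC)OC | intermediate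
14 | (2S,3S)-2-(dimethoxymethyl)-3-methyl-3-{3-methyl-1-[(trimethylsilyl)oxy]but-3-en-1-yl}cyclopentan-1-one | C=C(C)CC(O[Si](C)(C)C)[C@@]1(C)CCC(=O)[C@@H]1C(OC)OC | intermediate
15 | isopropylmagnesium chloride | CC(C)[Mg]Cl | starting material
16 | (1R,2R,3S)-2-(dimethoxymethyl)-3-methyl-3-{3-methyl-1-[(trimethylsilyl)oxy]but-3-en-1-yl}-1-(propan-2-yl)cyclopentan-1-ol | C=C(C)CC(O[Si](C)(C)C)[C@@]1(C)CC[C@@](O)(C(C)C)[C@@H]1C(OC)OC | intermediate
17 | C4 triethylsilyl ether of 16 | C=C(C)CC(O[Si](C)(C)C)[C@@]1(C)CC[C@@](O[Si](CC)(CC)CC)(C(C)C)[C@@H]1C(OC)OC | intermediate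
18 | C10 alcohol of 17 (acetal still in place) | C=C(C)CC(O)[C@@]1(C)CC[C@@](O[Si](CC)(CC)CC)(C(C)C)[C@@H]1C(OC)OC | intermediate
19 | (1R,2S,5R)-2-(1-hydroxy-3-methylbut-3-en-1-yl)-2-methyl-5-(propan-2-yl)-5-[(triethylsilyl)oxy]cyclopentane-1-carbaldehyde | C=C(C)CC(O)[C@@]1(C)CC[C@@](O[Si](CC)(CC)CC)(C(C)C)[C@@H]1C=O | intermediate
20 | (1R,2S,5R)-2-methyl-2-(3-methylbut-3-enoyl)-5-(propan-2-yl)-5-[(triethylsilyl)oxy]cyclopentane-1-carbaldehyde | C=C(C)CC(=O)[C@@]1(C)CC[C@@](O[Si](CC)(CC)CC)(C(C)C)[C@@H]1C=O | intermediate
21 | exo-methylene isomer of 22 (C8=CH2, C9H2) | O[C@H]1CC(=C)CC(=O)[C@@]2(C)CC[C@@](O[Si](CC)(CC)CC)(C(C)C)[C@H]12 | intermediate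
22 | (1R,3aS,8S,8aS)-8-hydroxy-3a,6-dimethyl-1-(propan-2-yl)-1-[(triethylsilyl)oxy]-2,3,3a,7,8,8a-hexahydroazulen-4(1H)-one | O[C@H]1CC(C)=CC(=O)[C@@]2(C)CC[C@@](O[Si](CC)(CC)CC)(C(C)C)[C@H]12 | intermediate
23 | (1R,3aS,8S,8aS)-1,8-dihydroxy-3a,6-dimethyl-1-(propan-2-yl)-2,3,3a,7,8,8a-hexahydroazulen-4(1H)-one | O[C@H]1CC(C)=CC(=O)[C@@]2(C)CC[C@@](O)(C(C)C)[C@H]12 | intermediate
24 | 3,4-dimethoxybenzoyl chloride | COc1ccc(C(=O)Cl)cc1OC | starting material
25 | (3R,3aS,4S,8aS)-3-hydroxy-6,8a-dimethyl-8-oxo-3-(propan-2-yl)-1,2,3,3a,4,5,8,8a-octahydroazulen-4-yl 3,4-dimethoxybenzoate | COc1ccc(C(=O)O[C@H]2CC(C)=CC(=O)[C@@]3(C)CC[C@@](O)(C(C)C)[C@H]23)cc1OC | target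

Total steps: 12. Longest linear sequence: 12 (from 1).

Steps most likely to fail

**Step 10.** The alkene sits two bonds from an acyl group and may be too weak a nucleophile. Alkene migration into conjugation, methyl transfer from aluminium to the aldehyde, or loss of the silyloxy group could then outrun ring closure. The fallback keeps the C6–C7 bond but makes C7 an allylmetal.
- It sets out from 17, whose methallyl group is chlorinated in an ene-type allylic chlorination (N-chlorosuccinimide, catalytic PhSeCl) to the 2-(chloromethyl)allyl bis-silyl ether F1.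
- The conditions of steps 8 and 9 then give the chloro hydroxy aldehyde F2 and the chloro keto aldehyde F3.
- CrCl2 in THF at high dilution (intramolecular Nozaki–Hiyama–Kishi allylation, aldehyde-selective) closes the ring.
- The route is rejoined at 21, before the DBU isomerisation to 22.

**Step 1.** Facial discrimination by the copper catalyst on the flat five-membered enone may be poor, or an isobutyl group may transfer in competition. The fallback builds the quaternary centre racemically and resolves it by reagent control.
- It sets out from 1: vinylmagnesium bromide, CuBr·SMe2 (10 mol %) and Me3SiCl give the racemic enol silane F4.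
- The conditions of steps 2 and 3 give the racemic vinyl keto acetal F5 and the racemic keto aldehyde F6.
- One antipode of B-methallyldiisopinocampheylborane then gives the carbinols of uniform C10 configuration F7.
- Under the conditions of step 5 the two ring antipodes become separable diastereomers, the unwanted ring antipode F8 and the wanted one.
- The route is rejoined at 14, obtained as a single C10 epimer.

**Step 8.** Hydrolysis of the crowded acetal may be slow, so the tertiary silyl ether could be lost or the silyloxy group eliminated from the aldehyde as it forms. The fallback unmasks the aldehyde without Brønsted acid and merges steps 7 and 8.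
- It sets out from 16: Et3SiOTf and 2,6-lutidine in CH2Cl2 at 0 °C silylate the C4 hydroxyl and convert the acetal into a lutidinium salt.
- Water cleaves that salt to the bis-silylated aldehyde F9.
- Citric acid in methanol at 0 °C then removes only the secondary trimethylsilyl ether.
- The route is rejoined at 19.

Further compounds
F1 | step 10 | 2-(chloromethyl)allyl analogue of 17 | ClCC(=C)CC(O[Si](C)(C)C)[C@@]1(C)CC[C@@](O[Si](CC)(CC)CC)(C(C)C)[C@@H]1C(OC)OC
F2 | step 10 | 2-(chloromethyl)allyl analogue of 19 | ClCC(=C)CC(O)[C@@]1(C)CC[C@@](O[Si](CC)(CC)CC)(C(C)C)[C@@H]1C=O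
F3 | step 10 | 2-(chloromethyl)allyl analogue of 20 | ClCC(=C)CC(=O)[C@@]1(C)CC[C@@](O[Si](CC)(CC)CC)(C(C)C)[C@@H]1C=O
F4 | step 1 | racemic [(3-ethenyl-3-methylcyclopent-1-en-1-yl)oxy]trimethylsilane | C=CC1(C)CCC(O[Si](C)(C)C)=C1
F5 | step 1 | racemic 2-(dimethoxymethyl)-3-ethenyl-3-methylcyclopentan-1-one | C=CC1(C)CCC(=O)C1C(OC)OC
F6 | step 1 | racemic 2-(dimethoxymethyl)-1-methyl-3-oxocyclopentane-1-carbaldehyde | O=CC1(C)CCC(=O)C1C(OC)OC
F7 | step 1 | 2-(dimethoxymethyl)-3-[(1S)-1-hydroxy-3-methylbut-3-en-1-yl]-3-methylcyclopentan-1-one, both ring antipodes | C=C(C)C[C@H](O)C1(C)CCC(=O)C1C(OC)OC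
F8 | step 1 | (2R,3R)-ring diastereomer of 14 with (1S)-carbinol centre | C=C(C)C[C@H](O[Si](C)(C)C)[C@]1(C)CCC(=O)[C@H]1C(OC)OC
F9 | step 8 | C10 trimethylsilyl ether of 19 | C=C(C)CC(O[Si](C)(C)C)[C@@]1(C)CC[C@@](O[Si](CC)(CC)CC)(C(C)C)[C@@H]1C=O
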